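**Retrosynthetic overview**
- Numbering: ring A is C1' (ether O), C2' (OMe), C3' (Br), C4' (H), C5' (Br), C6' (Br); ring B is C1 (ether O), C2 (H), C3 (Br), C4 (H), C5 (Br), C6 (OH).
- Feature the plan rests on: C2–C3–C4–C5 of ring B (H, Br, H, Br) is the C6–C5–C4–C3 diene of 3,5-dibromo-2-pyrone, and the vicinal pair C1(OAr)/C6(OH) is the two-carbon unit of an aryloxyketene bis-silyl acetal. Ring B is therefore cut at C1–C2 and C5–C6 and is the only ring built ([4+2], then loss of CO2 and silanol).
- The ketene acetal comes from (2,3,5-tribromo-6-methoxyphenoxy)acetic acid. Ring A is only decorated: C6'–Br by phenol-directed bromination of 4-nitroguaiacol, C3'/C5'–Br by bromination ortho to a C4' amino group (from the nitro group), which is then removed.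
- The dibromopyrone comes from coumalic acid by bromodecarboxylation and C3 bromination; the last step is O-desilylation.

Key step: step 9

Assumption: the target has no stereocentre and, with C2–H ortho to the ether oxygen on ring B, no configurationally stable diaryl ether axis; it is a single achiral compound and no stereocontrol is needed.

**Route**

Step 1
Reactants: 1 2-methoxy-4-nitrophenol (4-nitroguaiacol)
Product: 2 2-bromo-6-methoxy-4-nitrophenol
Conditions: Br2 (1.05 equiv), AcOH, rt
Reagents that add atoms: bromine, BrBr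
Why: Electrophilic aromatic bromination; the free phenol directs to its only open ortho position (future C6'), which is also meta to the nitro group, as in the bromination of vanillin-type guaiacols.

Step 2
Reactants: 2 2-bromo-6-methoxy-4-nitrophenol; 3 methyl bromoacetate
Product: 4 methyl 2-(2-bromo-6-methoxy-4-nitrophenoxy)acetate
Conditions: K2CO3, DMF, 60 °C
Reagents that add atoms: none
Why: Williamson ether synthesis; the acidic nitrophenol is fully ionised by carbonate, and the primary α-bromo ester is reactive enough in DMF to alkylate the hindered, weakly nucleophilic phenoxide.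

Step 3
Reactants: 4 methyl 2-(2-bromo-6-methoxy-4-nitrophenoxy)acetate
Product: 5 methyl 2-(4-amino-2-bromo-6-methoxyphenoxy)acetate
Conditions: Fe powder, AcOH, EtOH/H2O, 70 °C
Reagents that add atoms: none
Why: Béchamp-type dissolving-metal nitro reduction, which leaves the aryl bromide and the ester untouched, unlike catalytic hydrogenation.

Step 4
Reactants: 5 methyl 2-(4-amino-2-bromo-6-methoxyphenoxy)acetate
Product: 6 methyl 2-(4-amino-2,3,5-tribromo-6-methoxyphenoxy)acetate
Conditions: NBS (2.05 equiv), MeCN, 0 °C → rt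
Reagents that add atoms: N-bromosuccinimide, O=C1CCC(=O)N1Br
Why: Electrophilic bromination of an aniline; C3' and C5' are the only unsubstituted ring carbons and both are ortho to the amino group, so the regiochemistry is fixed by the substrate.

Step 5
Reactants: 6 methyl 2-(4-amino-2,3,5-tribromo-6-methoxyphenoxy)acetate
Product: 7 2-(4-amino-2,3,5-tribromo-6-methoxyphenoxy)acetic acid
Conditions: LiOH·H2O, THF/H2O, rt; then 1 M HCl to pH 2
Reagents that add atoms: lithium hydroxide, [Li+].[OH-]
Why: Saponification (BAc2 ester hydrolysis); the doubly ortho-brominated aniline is too weakly basic to form a zwitterion, so the acid should extract normally after acidification.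

Step 6
Reactants: 7 2-(4-amino-2,3,5-tribromo-6-methoxyphenoxy)acetic acid
Product: 9 2-(2,3,5-tribromo-6-methoxyphenoxy)acetic acid, via arenediazonium hydrogensulfate 8 (not isolated)
Conditions: NaNO2, conc. H2SO4/AcOH, 0–10 °C; then 50% aq. H3PO2, 0 °C → rt
Reagents that add atoms: none
Why: Diazotisation followed by hypophosphorous acid reduction (reductive deamination); nitrosylsulfuric acid is the standard medium for weakly basic 2,6-dibromoanilines, and the radical-chain reduction replaces N2+ by H to leave C4'–H.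

Step 7
Reactants: 10 coumalic acid
Product: 12 3,5-dibromo-2H-pyran-2-one, via 5-bromo-2H-pyran-2-one 11 (not isolated)
Conditions: NBS (2.5 equiv), LiOAc (cat.), MeCN/H2O, rt
Reagents that add atoms: N-bromosuccinimide, O=C1CCC(=O)N1Br
Why: Catalytic Hunsdiecker-type bromodecarboxylation: Br+ attacks the carboxyl-bearing C5 (an enol-ether β-carbon) with loss of CO2, and a second electrophilic bromination then takes place at C3, the other nucleophilic carbon of the pyrone.

Step 8
Reactants: 9 2-(2,3,5-tribromo-6-methoxyphenoxy)acetic acid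
Product: 14 1,1-bis(trimethylsilyloxy)-2-(2,3,5-tribromo-6-methoxyphenoxy)ethene, via trimethylsilyl ester 13 (not isolated)
Conditions: TMSOTf (2.3 equiv), Et3N (3 equiv), Et2O, 0 °C → rt; pentane, decant from Et3NH·OTf, concentrate under Ar; used crude
Reagents that add atoms: trimethylsilyl trifluoromethanesulfonate, C[Si](C)(C)OS(=O)(=O)C(F)(F)F
Why: Soft enolisation: the acid is O-silylated, then silyl triflate activation of the ester carbonyl lets triethylamine remove the α-proton acidified by the aryloxy group; no strong base touches the C4'–H flanked by two bromines, and two equal silyloxy groups leave no alkene geometry to control.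

Step 9
Reactants: 14 1,1-bis(trimethylsilyloxy)-2-(2,3,5-tribromo-6-methoxyphenoxy)ethene; 12 3,5-dibromo-2H-pyran-2-one
Product: 17 [2,4-dibromo-6-(2,3,5-tribromo-6-methoxyphenoxy)phenoxy]trimethylsilane, via bridged lactone cycloadduct 15 (not isolated), via cyclohexadienone bis-silyl ketal 16 (not isolated)
Conditions: 14 (2 equiv), PhMe, 110 °C, sealed tube, Ar; crude taken on
Reagents that add atoms: none
Why: The electron-rich ketene acetal 14 and the electron-poor C3=C4–C5=C6 diene of 12 should combine in a polarised, probably asynchronous inverse-electron-demand [4+2] cycloaddition to the 2-oxabicyclo[2.2.2]octenone 15; retro-[4+2] loss of CO2 then gives diene 16, and 1,2-elimination of trimethylsilanol across the ketal carbon and the adjacent CH(OAr) aromatises ring B. The closest known reaction type is the benzannulation of electron-poor 2-pyrones with 1,1-dialkoxy- and 1,1,2-trialkoxyethenes to aryl ethers, together with the cycloadditions of 3,5-dibromo-2-pyrone with enol ethers. Ring B is closed intermolecularly as a six-membered carbocycle in the [4+2] mode, C2–C5 coming from the pyrone and C1 and C6 from the acetal, with formation of the C1–C2 and C5–C6 bonds. No stereocentre is set: the sp3 centres of 15 and 16 form as mixtures and are all erased on aromatisation. The selectivity needed is regiochemical (aryloxy-bearing carbon to pyrone C6, acetal carbon to pyrone C3); it is secured because the two silyloxy groups outweigh the single electron-poor aryloxy group and make the CH(OAr) carbon the nucleophilic terminus, which pairs with C6, the vinylogous-lactone electrophilic end of the diene, the orientation known for donor alkenes with 3-bromo-2-pyrones. Aromatisation can only expel silanol, because the aryloxy carbon has no neighbouring sp3 C–H, and loss of either silyloxy group leaves the same silyl ether.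

Step 10
Reactants: 17 [2,4-dibromo-6-(2,3,5-tribromo-6-methoxyphenoxy)phenoxy]trimethylsilane
Product: 18 2,4-dibromo-6-(2,3,5-tribromo-6-methoxyphenoxy)phenol
Conditions: 1 M HCl, THF/MeOH, rt
Reagents that add atoms: none
Why: Acid-catalysed solvolysis of an aryl trimethylsilyl ether; the aryl bromides, the methyl ether and the diaryl ether are inert under these conditions.

**Compound list**

1 | 2-methoxy-4-nitrophenol | COc1cc([N+](=O)[O-])ccc1O | starting material
2 | 2-bromo-6-methoxy-4-nitrophenol | COc1cc([N+](=O)[O-])cc(Br)c1O | intermediate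
3 | methyl bromoacetate | COC(=O)CBr | starting material
4 | methyl 2-(2-bromo-6-methoxy-4-nitrophenoxy)acetate | COC(=O)COc1c(Br)cc([N+](=O)[O-])cc1OC | intermediate
5 | methyl 2-(4-amino-2-bromo-6-methoxyphenoxy)acetate | COC(=O)COc1c(Br)cc(N)cc1OC | intermediate
6 | methyl 2-(4-amino-2,3,5-tribromo-6-methoxyphenoxy)acetate | COC(=O)COc1c(Br)c(Br)c(N)c(Br)c1OC | intermediate
7 | 2-(4-amino-2,3,5-tribromo-6-methoxyphenoxy)acetic acid | OC(=O)COc1c(Br)c(Br)c(N)c(Br)c1OC | intermediate
8 | 2,3,6-tribromo-4-(carboxymethoxy)-5-methoxybenzenediazonium hydrogensulfate | OC(=O)COc1c(Br)c(Br)c([N+]#N)c(Br)c1OC.OS(=O)(=O)[O-] | intermediate (not isolated)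
9 | 2-(2,3,5-tribromo-6-methoxyphenoxy)acetic acid | OC(=O)COc1c(Br)c(Br)cc(Br)c1OC | intermediate
10 | coumalic acid (2-oxo-2H-pyran-5-carboxylic acid) | O=C(O)C1=COC(=O)C=C1 | starting material
11 | 5-bromo-2H-pyran-2-one | O=C1OC=C(Br)C=C1 | intermediate (not isolated)
12 | 3,5-dibromo-2H-pyran-2-one | O=C1OC=C(Br)C=C1Br | intermediate
13 | trimethylsilyl 2-(2,3,5-tribromo-6-methoxyphenoxy)acetate | C[Si](C)(C)OC(=O)COc1c(Br)c(Br)cc(Br)c1OC | intermediate (not isolated)
14 | 1,1-bis(trimethylsilyloxy)-2-(2,3,5-tribromo-6-methoxyphenoxy)ethene | COc1c(Br)cc(Br)c(Br)c1OC=C(O[Si](C)(C)C)O[Si](C)(C)C | intermediate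
15 | 4,7-dibromo-5,5-bis(trimethylsilyloxy)-6-(2,3,5-tribromo-6-methoxyphenoxy)-2-oxabicyclo[2.2.2]oct-7-en-3-one (racemic, diastereomer mixture) | O=C1OC2C(Br)=CC1(Br)C(O[Si](C)(C)C)(O[Si](C)(C)C)C2Oc1c(Br)c(Br)cc(Br)c1OC | intermediate (not isolated)
16 | 1,3-dibromo-6,6-bis(trimethylsilyloxy)-5-(2,3,5-tribromo-6-methoxyphenoxy)cyclohexa-1,3-diene (racemic) | C[Si](C)(C)OC1(O[Si](C)(C)C)C(Br)=CC(Br)=CC1Oc1c(Br)c(Br)cc(Br)c1OC | intermediate (not isolated)
17 | [2,4-dibromo-6-(2,3,5-tribromo-6-methoxyphenoxy)phenoxy]trimethylsilane | COc1c(Br)cc(Br)c(Br)c1Oc1cc(Br)cc(Br)c1O[Si](C)(C)C | intermediate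
18 | 2,4-dibromo-6-(2,3,5-tribromo-6-methoxyphenoxy)phenol | COc1c(Br)cc(Br)c(Br)c1Oc1cc(Br)cc(Br)c1O | target

**Step count and risks**

Total step count: 10. Longest linear sequence: 9 steps (steps 1–6, 8, 9, 10); the pyrone branch is one step (step 7).

Steps most likely to fail:

1. Step 9 (key step). Three things may go wrong.
   - The ketene acetal may be consumed by protodesilylation (by moisture or by the silanol that aromatisation releases) or by O-to-C silyl migration before it engages the hindered diene.
   - The first bond may form at pyrone C6 without closure onto the brominated C3, draining material into open-chain silyl-transfer products.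
   - The addition may take the reverse orientation.

   The fallback forms the C1–O bond by known chemistry; it sets out from 2 and rejoins the route at 18. The phenoxide of 2 is used in a nucleophilic aromatic substitution on 2,4-dibromo-6-fluorobenzaldehyde (O=Cc1c(F)cc(Br)cc1Br; Cs2CO3, DMSO, 100 °C), which should give 2,4-dibromo-6-(2-bromo-6-methoxy-4-nitrophenoxy)benzaldehyde F1. Baeyer–Villiger (Dakin-type) oxidation with mCPBA in CH2Cl2 should give 2,4-dibromo-6-(2-bromo-6-methoxy-4-nitrophenoxy)phenyl formate F2, which K2CO3 (cat.) in MeOH cleaves to 2,4-dibromo-6-(2-bromo-6-methoxy-4-nitrophenoxy)phenol F3. Fe/AcOH reduces the nitro group to 6-(4-amino-2-bromo-6-methoxyphenoxy)-2,4-dibromophenol F4. NBS (2 equiv) then brominates C3' and C5', the only positions ortho to the amino group (ring B has no free position ortho or para to its OH), to give 6-(4-amino-2,3,5-tribromo-6-methoxyphenoxy)-2,4-dibromophenol F5. Diazotisation (NaNO2, H2SO4/AcOH) to 2,3,6-tribromo-4-(3,5-dibromo-2-hydroxyphenoxy)-5-methoxybenzenediazonium hydrogensulfate F6 and H3PO2 reduction then gives 18.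

2. Step 8. Enolisation may stop at silyl ester 13 or divert to C-silylation, and the labile bis-TMS acetal may hydrolyse back while the ammonium salt is removed.

   The fallback replaces soft enolisation by amide-base enolisation of a preformed, more robust silyl ester; it sets out from 9 and rejoins at 18. TBSCl/imidazole in DMF converts 9 into tert-butyldimethylsilyl 2-(2,3,5-tribromo-6-methoxyphenoxy)acetate F7. LiHMDS with TBSCl present (THF/DMPU, −78 °C → rt; a chelated glycolate-type enolate, with a base too weak to metalate C4'–H) gives the isolable 1,1-bis(tert-butyldimethylsilyloxy)-2-(2,3,5-tribromo-6-methoxyphenoxy)ethene F8. Heating F8 with 12 in toluene or xylene (110–130 °C) should pass through 4,7-dibromo-5,5-bis(tert-butyldimethylsilyloxy)-6-(2,3,5-tribromo-6-methoxyphenoxy)-2-oxabicyclo[2.2.2]oct-7-en-3-one F9 and 1,3-dibromo-6,6-bis(tert-butyldimethylsilyloxy)-5-(2,3,5-tribromo-6-methoxyphenoxy)cyclohexa-1,3-diene F10 to tert-butyl[2,4-dibromo-6-(2,3,5-tribromo-6-methoxyphenoxy)phenoxy]dimethylsilane F11. TBAF/AcOH in THF then gives 18.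

3. Step 6. Diazotisation of the weakly basic, doubly ortho-brominated amine may be incomplete, and the diazonium ion may undergo hydrolysis or halide displacement in the aqueous acid before it is reduced.

   The fallback moves the deamination to the ester stage under anhydrous diazotisation with an isolated salt; it sets out from 6 and rejoins at 9. NOBF4 in MeCN (−20 °C, precipitation with Et2O) gives 2,3,6-tribromo-5-methoxy-4-(2-methoxy-2-oxoethoxy)benzenediazonium tetrafluoroborate F12. Copper-catalysed hydrodediazoniation (50% aq. H3PO2, cat. Cu2O, CHCl3, 0 °C → rt) gives methyl 2-(2,3,5-tribromo-6-methoxyphenoxy)acetate F13. LiOH in THF/H2O followed by HCl then gives 9.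

**Further compounds**

F1 | step 9 | 2,4-dibromo-6-(2-bromo-6-methoxy-4-nitrophenoxy)benzaldehyde | COc1cc([N+](=O)[O-])cc(Br)c1Oc1cc(Br)cc(Br)c1C=O
F2 | step 9 | 2,4-dibromo-6-(2-bromo-6-methoxy-4-nitrophenoxy)phenyl formate | COc1cc([N+](=O)[O-])cc(Br)c1Oc1cc(Br)cc(Br)c1OC=O
F3 | step 9 | 2,4-dibromo-6-(2-bromo-6-methoxy-4-nitrophenoxy)phenol | COc1cc([N+](=O)[O-])cc(Br)c1Oc1cc(Br)cc(Br)c1O
F4 | step 9 | 6-(4-amino-2-bromo-6-methoxyphenoxy)-2,4-dibromophenol | COc1cc(N)cc(Br)c1Oc1cc(Br)cc(Br)c1O
F5 | step 9 | 6-(4-amino-2,3,5-tribromo-6-methoxyphenoxy)-2,4-dibromophenol | COc1c(Br)c(N)c(Br)c(Br)c1Oc1cc(Br)cc(Br)c1O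
F6 | step 9 | 2,3,6-tribromo-4-(3,5-dibromo-2-hydroxyphenoxy)-5-methoxybenzenediazonium hydrogensulfate | COc1c(Br)c([N+]#N)c(Br)c(Br)c1Oc1cc(Br)cc(Br)c1O.OS(=O)(=O)[O-]
F7 | step 8 | tert-butyldimethylsilyl 2-(2,3,5-tribromo-6-methoxyphenoxy)acetate | CC(C)(C)[Si](C)(C)OC(=O)COc1c(Br)c(Br)cc(Br)c1OC
F8 | step 8 | 1,1-bis(tert-butyldimethylsilyloxy)-2-(2,3,5-tribromo-6-methoxyphenoxy)ethene | COc1c(Br)cc(Br)c(Br)c1OC=C(O[Si](C)(C)C(C)(C)C)O[Si](C)(C)C(C)(C)C
F9 | step 8 | 4,7-dibromo-5,5-bis(tert-butyldimethylsilyloxy)-6-(2,3,5-tribromo-6-methoxyphenoxy)-2-oxabicyclo[2.2.2]oct-7-en-3-one | O=C1OC2C(Br)=CC1(Br)C(O[Si](C)(C)C(C)(C)C)(O[Si](C)(C)C(C)(C)C)C2Oc1c(Br)c(Br)cc(Br)c1OC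
F10 | step 8 | 1,3-dibromo-6,6-bis(tert-butyldimethylsilyloxy)-5-(2,3,5-tribromo-6-methoxyphenoxy)cyclohexa-1,3-diene | CC(C)(C)[Si](C)(C)OC1(O[Si](C)(C)C(C)(C)C)C(Br)=CC(Br)=CC1Oc1c(Br)c(Br)cc(Br)c1OC
F11 | step 8 | tert-butyl[2,4-dibromo-6-(2,3,5-tribromo-6-methoxyphenoxy)phenoxy]dimethylsilane | COc1c(Br)cc(Br)c(Br)c1Oc1cc(Br)cc(Br)c1O[Si](C)(C)C(C)(C)C
F12 | step 6 | 2,3,6-tribromo-5-methoxy-4-(2-methoxy-2-oxoethoxy)benzenediazonium tetrafluoroborate | COC(=O)COc1c(Br)c(Br)c([N+]#N)c(Br)c1OC.F[B-](F)(F)F
F13 | step 6 | methyl 2-(2,3,5-tribromo-6-methoxyphenoxy)acetate | COC(=O)COc1c(Br)c(Br)cc(Br)c1OC
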